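Cuts: ring B at O1–C2 and C4–C4a (this releases 3-methylbut-2-enal and a triphenol), then ring A at C8–C8a, then the resulting heterocycle at C5–C6 and at its lactone C–O bond.
Enabling feature (chromene numbering): ring A (C4a, C5, C6, C7, C8, C8a) has oxygen on C7 and C8a, an ester on C6 and hydrogen on C4a. Moving the carbonyl carbon C8a from C8 to the oxygen on C7 therefore gives an isomeric 2-pyrone-5-carboxylate, in which C8 is the first methylene of the chain at pyrone position 6.
Forward order: a prenylated β-keto ester (C6, C7, C8) and an arylethyl ynoate (C8a, C4a, C5) are made separately and joined to the pyrone ring. Methoxide then converts the pyrone into carbocyclic ring A, and ring B is closed last on O8a and C4a.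
All four substituents of ring A are fixed by acyclic carbonyl chemistry, so no aromatic substitution is needed before the last step.
Stereochemistry: the target has no stereocentre, C3=C4 is cis by ring constraint and the prenyl alkene has no geometry, so nothing has to be controlled.

Key step: step 7

Assumption: the aryl silyl ether is taken to be methanolysed faster than ring A closes, so the in-flask species 14 and 15 are drawn as free phenols in neutral form although they are present as sodium salts. TBS = tert-butyldimethylsilyl, TIPS = triisopropylsilyl.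

Step 1
Reactants: 1 methyl acetoacetate; 2 prenyl bromide (1-bromo-3-methylbut-2-ene)
Product: 4 methyl 7-methyl-3-oxooct-6-enoate, via acetoacetate dianion 3 (not isolated)
Conditions: NaH, THF, 0 °C; n-BuLi, 0 °C; 2, 0 °C to rt; aq. HCl
Reagents that add atoms: none
Why: In this γ-alkylation of the acetoacetate dianion, the terminal carbanion is by far the more nucleophilic site, so the allylic bromide is taken up there by SN2 and the future C8 ends up next to its prenyl group.

Step 2
Reactants: 5 methyl 3-(4-hydroxyphenyl)propanoate
Product: 6 methyl 3-[4-(tert-butyldimethylsilyloxy)phenyl]propanoate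
Conditions: TBSCl, imidazole, DMF, rt
Reagents that add atoms: tert-butyldimethylsilyl chloride (TBSCl), CC(C)(C)[Si](C)(C)Cl
Why: This is a standard imidazole-promoted silylation of a phenol, and it masks the acidic OH against the hydride, ylide and organolithium reagents of the next three steps.

Step 3
Reactants: 6 methyl 3-[4-(tert-butyldimethylsilyloxy)phenyl]propanoate
Product: 8 3-[4-(tert-butyldimethylsilyloxy)phenyl]propanal, via aluminium hemiacetal 7 (not isolated)
Conditions: i-Bu2AlH (1.05 equiv), CH2Cl2, −78 °C; MeOH, then aq. potassium sodium tartrate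
Reagents that add atoms: none
Why: This is a partial reduction of a methyl ester, in which adduct 7 does not collapse at −78 °C, so the aldehyde appears only on quench and is not reduced further.

Step 4
Reactants: 8 3-[4-(tert-butyldimethylsilyloxy)phenyl]propanal
Product: 9 tert-butyl[4-(4,4-dibromobut-3-en-1-yl)phenoxy]dimethylsilane
Conditions: CBr4, PPh3, CH2Cl2, 0 °C
Reagents that add atoms: carbon tetrabromide, BrC(Br)(Br)Br
Why: In this first stage of the Corey–Fuchs sequence, the dibromomethylene ylide formed in situ undergoes a Wittig reaction with the unhindered aldehyde, and aryl silyl ethers tolerate these conditions.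

Step 5
Reactants: 9 tert-butyl[4-(4,4-dibromobut-3-en-1-yl)phenoxy]dimethylsilane
Product: 11 methyl 5-[4-(tert-butyldimethylsilyloxy)phenyl]pent-2-ynoate, via lithium acetylide 10 (not isolated)
Conditions: n-BuLi (2.1 equiv), THF, −78 to 0 °C; ClCO2Me, −78 °C to rt
Reagents that add atoms: methyl chloroformate, COC(=O)Cl
Why: In this second stage of the Corey–Fuchs sequence, lithium–bromine exchange and loss of HBr (Fritsch–Buttenberg–Wiechell type collapse) give the acetylide, which the chloroformate acylates at carbon.

Step 6
Reactants: 4 methyl 7-methyl-3-oxooct-6-enoate; 11 methyl 5-[4-(tert-butyldimethylsilyloxy)phenyl]pent-2-ynoate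
Product: 13 methyl 4-{2-[4-(tert-butyldimethylsilyloxy)phenyl]ethyl}-6-(4-methylpent-3-en-1-yl)-2-oxo-2H-pyran-5-carboxylate, via Michael adduct 12 (not isolated)
Conditions: 4 (1.3 equiv), KOt-Bu (20 mol %), toluene, 4 Å MS, 90 °C; AcOH
Reagents that add atoms: none
Why: This is the classical base-catalysed Michael addition of a β-keto ester to an alk-2-ynoate followed by enol lactonisation to a 2-pyrone-5-carboxylate, in which the excess of 4 keeps its enolate the strongest base present (sparing the silyl ether and the propargylic CH2) and the sieves take up methanol to pull the equilibrium to the neutral pyrone.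

Step 7
Reactants: 13 methyl 4-{2-[4-(tert-butyldimethylsilyloxy)phenyl]ethyl}-6-(4-methylpent-3-en-1-yl)-2-oxo-2H-pyran-5-carboxylate
Product: 16 methyl 2,4-dihydroxy-6-[2-(4-hydroxyphenyl)ethyl]-3-(3-methylbut-2-en-1-yl)benzoate, via open-chain keto diester 14 (not isolated), via cyclohexenedione 15 (not isolated)
Conditions: NaOMe (6 equiv, 2 M), dry MeOH, reflux, Ar; 1 M HCl, 0 °C
Reagents that add atoms: none
Why: Proposed new method: methoxide adds to the lactone carbonyl C8a and cleaves its bond to the C7 enol oxygen, giving the delocalised anion of acylglutaconate 14 (the aryl silyl ether is methanolysed on the way), and re-closure through oxygen only leads back to the pyrone. The minor enolate at the prenyl-bearing methylene C8 attacks the C8a ester, methoxide leaves, and diketone 15 tautomerises at once to the phenoxide of 16, which cannot reopen. Ring A closes in a 6-(enolendo)-exo-trig Dieckmann mode, and this is the only carbon closure open to 14, because every other carbanion/carbonyl pair would form a four-membered ring. The closest known reaction types are the base-induced opening and Claisen re-closure of acylpyrones to resorcinols and the Michael–Dieckmann route to dihydroresorcylates in NaOMe/MeOH, in which a ketone alpha-carbon also cyclises onto an ester while a more acidic site carries the charge. The selectivity needed is carbon over oxygen acylation, and it is supplied by thermodynamics (reversible lactone, irreversible aromatisation), while rotation about C4a–C5 in the anion is harmless because both geometries interconvert. No stereocentre is formed, and dry concentrated NaOMe is used to raise the share of the C8 enolate and to exclude saponification and hydroxide-driven deacylation at C7.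

Step 8
Reactants: 16 methyl 2,4-dihydroxy-6-[2-(4-hydroxyphenyl)ethyl]-3-(3-methylbut-2-en-1-yl)benzoate; 17 3-methylbut-2-enal
Product: 19 methyl 7-hydroxy-5-[2-(4-hydroxyphenyl)ethyl]-2,2-dimethyl-8-(3-methylbut-2-en-1-yl)-2H-chromene-6-carboxylate, via ortho-quinone methide 18 (not isolated)
Conditions: 17 (2 equiv), ethylenediammonium diacetate (20 mol %), toluene, reflux
Reagents that add atoms: none
Why: In this well-known formal [3+3] chromene synthesis on resorcinols (Knoevenagel-type condensation, loss of water to 18, oxa-6π electrocyclisation), C4a is the only free carbon of ring A, the chelated C7 hydroxyl has no free ortho position, and the monophenol ring is too weak a nucleophile under these mild conditions.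

Compound list
1 | methyl acetoacetate | COC(=O)CC(C)=O | starting material
2 | prenyl bromide (1-bromo-3-methylbut-2-ene) | CC(C)=CCBr | starting material
3 | sodium lithium dianion of methyl acetoacetate (in-flask species) | [Na+].[Li+].COC([O-])=CC([O-])=C | intermediate
4 | methyl 7-methyl-3-oxooct-6-enoate | COC(=O)CC(=O)CCC=C(C)C | intermediate
5 | methyl 3-(4-hydroxyphenyl)propanoate | COC(=O)CCc1ccc(O)cc1 | starting material
6 | methyl 3-[4-(tert-butyldimethylsilyloxy)phenyl]propanoate | COC(=O)CCc1ccc(O[Si](C)(C)C(C)(C)C)cc1 | intermediate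
7 | diisobutylaluminium 1-methoxy-3-[4-(tert-butyldimethylsilyloxy)phenyl]propan-1-olate (racemic, in-flask species) | COC(CCc1ccc(O[Si](C)(C)C(C)(C)C)cc1)O[Al](CC(C)C)CC(C)C | intermediate
8 | 3-[4-(tert-butyldimethylsilyloxy)phenyl]propanal | O=CCCc1ccc(O[Si](C)(C)C(C)(C)C)cc1 | intermediate
9 | tert-butyl[4-(4,4-dibromobut-3-en-1-yl)phenoxy]dimethylsilane | BrC(Br)=CCCc1ccc(O[Si](C)(C)C(C)(C)C)cc1 | intermediate
10 | {4-[4-(tert-butyldimethylsilyloxy)phenyl]but-1-yn-1-yl}lithium (in-flask species) | [Li]C#CCCc1ccc(O[Si](C)(C)C(C)(C)C)cc1 | intermediate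
11 | methyl 5-[4-(tert-butyldimethylsilyloxy)phenyl]pent-2-ynoate | COC(=O)C#CCCc1ccc(O[Si](C)(C)C(C)(C)C)cc1 | intermediate
12 | dimethyl (2Z)-3-{2-[4-(tert-butyldimethylsilyloxy)phenyl]ethyl}-4-(5-methylhex-4-enoyl)pent-2-enedioate (the lactonising geometry is shown; C4 is labile and racemic; in-flask species) | COC(=O)/C=C(/CCc1ccc(O[Si](C)(C)C(C)(C)C)cc1)C(C(=O)OC)C(=O)CCC=C(C)C | intermediate
13 | methyl 4-{2-[4-(tert-butyldimethylsilyloxy)phenyl]ethyl}-6-(4-methylpent-3-en-1-yl)-2-oxo-2H-pyran-5-carboxylate | COC(=O)C1=C(CCC=C(C)C)OC(=O)C=C1CCc1ccc(O[Si](C)(C)C(C)(C)C)cc1 | intermediate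
14 | dimethyl (2Z)-3-[2-(4-hydroxyphenyl)ethyl]-4-(5-methylhex-4-enoyl)pent-2-enedioate (present as sodium salt; C4 is labile; in-flask species) | COC(=O)/C=C(/CCc1ccc(O)cc1)C(C(=O)OC)C(=O)CCC=C(C)C | intermediate
15 | methyl 6-[2-(4-hydroxyphenyl)ethyl]-3-(3-methylbut-2-en-1-yl)-2,4-dioxocyclohex-5-ene-1-carboxylate (labile centres, in-flask species) | COC(=O)C1C(=O)C(CC=C(C)C)C(=O)C=C1CCc1ccc(O)cc1 | intermediate
16 | methyl 2,4-dihydroxy-6-[2-(4-hydroxyphenyl)ethyl]-3-(3-methylbut-2-en-1-yl)benzoate | COC(=O)c1c(O)c(CC=C(C)C)c(O)cc1CCc1ccc(O)cc1 | intermediate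
17 | 3-methylbut-2-enal | CC(C)=CC=O | starting material
18 | methyl (3Z)-6-hydroxy-2-[2-(4-hydroxyphenyl)ethyl]-5-(3-methylbut-2-en-1-yl)-3-(3-methylbut-2-en-1-ylidene)-4-oxocyclohexa-1,5-diene-1-carboxylate (in-flask species) | COC(=O)C1=C(CCc2ccc(O)cc2)/C(=C/C=C(C)C)C(=O)C(CC=C(C)C)=C1O | intermediate
19 | methyl 7-hydroxy-5-[2-(4-hydroxyphenyl)ethyl]-2,2-dimethyl-8-(3-methylbut-2-en-1-yl)-2H-chromene-6-carboxylate (CNP0133674.0) | COC(=O)c1c(O)c(CC=C(C)C)c2c(c1CCc1ccc(O)cc1)C=CC(C)(C)O2 | target

Total step count: 8. Longest linear sequence: 7 (steps 2 to 8).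

Steps most likely to fail

Step 7.
- **Risk:** the opened anion may stay inert because deprotonation at C8 is too rare. It may also be eroded by retro-Claisen loss of the 5-methylhex-4-enoyl group or by conjugate attack of methoxide at pyrone position 6.
- **Approach:** the fallback uses known chemistry only, builds ring A one oxidation level lower and adds the prenyl group last. It sets out from aldehyde 8 and methyl acetoacetate 1 and returns at 16.
- **Route:** Wittig olefination of 8 with methyl (triphenylphosphoranylidene)acetate in CH2Cl2 gives methyl (E)-5-[4-(tert-butyldimethylsilyloxy)phenyl]pent-2-enoate F1. Michael addition of 1 and Dieckmann closure in NaOMe/MeOH at reflux, with the silyl ether shed, gives the dihydroresorcylate methyl 2-hydroxy-6-[2-(4-hydroxyphenyl)ethyl]-4-oxocyclohex-2-ene-1-carboxylate F2. I2 (20 mol %) in DMSO at 80 °C dehydrogenates it to methyl 2,4-dihydroxy-6-[2-(4-hydroxyphenyl)ethyl]benzoate F3. Friedel–Crafts prenylation with 3-methylbut-2-en-1-ol over acidic Al2O3 in 1,2-dichloroethane at reflux should go mainly to the carbon between the two hydroxyls and give 16.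

Step 6.
- **Risk:** conjugate addition to the β-alkyl ynoate may be slow. Base-induced migration of the triple bond towards the arene, self-condensation of the keto ester and creeping loss of the silyl group would then gain ground.
- **Approach:** the fallback replaces the triple bond by a leaving group on the acceptor, so that the C–C bond forms by vinylic substitution. It sets out from ynoate 11 and returns at pyrone 13.
- **Route:** NaI in AcOH at 80 °C adds HI in the anti sense to give methyl (Z)-5-[4-(tert-butyldimethylsilyloxy)phenyl]-3-iodopent-2-enoate F4. The preformed sodium enolate of 4 (NaH, THF, two equivalents, 0 °C to rt) displaces iodide by addition–elimination with retention of geometry. This gives adduct 12 with the ester already cis to the keto ester carbon. After an AcOH quench, warming in toluene over 4 Å sieves completes the lactonisation to 13.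

Step 8.
- **Risk:** attack at C4a, crowded by the arylethyl chain, may be slower than self-condensation of the enal, and forcing conditions could draw the monophenol ring into the reaction.
- **Approach:** the fallback forms the ether first and then makes the C–C bond by a sigmatropic shift. It sets out from 16 and returns at 19.
- **Route:** TIPSCl and imidazole in DMF at 0 °C should silylate the unhindered monophenol and give methyl 2,4-dihydroxy-3-(3-methylbut-2-en-1-yl)-6-{2-[4-(triisopropylsilyloxy)phenyl]ethyl}benzoate F5. O-Alkylation of the non-chelated hydroxyl with 3-chloro-3-methylbut-1-yne (CuCl2 catalyst, 1,8-diazabicyclo[5.4.0]undec-7-ene, MeCN, 0 °C) gives methyl 2-hydroxy-3-(3-methylbut-2-en-1-yl)-4-[(2-methylbut-3-yn-2-yl)oxy]-6-{2-[4-(triisopropylsilyloxy)phenyl]ethyl}benzoate F6. Heating in xylene at 140 °C triggers the aromatic propargyl Claisen rearrangement to C4a (the other ortho carbon is blocked), a 1,5-hydrogen shift and oxa-6π closure. The product is methyl 7-hydroxy-2,2-dimethyl-8-(3-methylbut-2-en-1-yl)-5-{2-[4-(triisopropylsilyloxy)phenyl]ethyl}-2H-chromene-6-carboxylate F7. Bu4NF in THF at 0 °C then gives 19.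

Further compounds
F1 | step 7 | methyl (E)-5-[4-(tert-butyldimethylsilyloxy)phenyl]pent-2-enoate | COC(=O)/C=C/CCc1ccc(O[Si](C)(C)C(C)(C)C)cc1
F2 | step 7 | methyl 2-hydroxy-6-[2-(4-hydroxyphenyl)ethyl]-4-oxocyclohex-2-ene-1-carboxylate (racemic, centres removed in the next operation) | COC(=O)C1C(O)=CC(=O)CC1CCc1ccc(O)cc1
F3 | step 7 | methyl 2,4-dihydroxy-6-[2-(4-hydroxyphenyl)ethyl]benzoate | COC(=O)c1c(O)cc(O)cc1CCc1ccc(O)cc1
F4 | step 6 | methyl (Z)-5-[4-(tert-butyldimethylsilyloxy)phenyl]-3-iodopent-2-enoate | COC(=O)/C=C(\I)CCc1ccc(O[Si](C)(C)C(C)(C)C)cc1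
F5 | step 8 | methyl 2,4-dihydroxy-3-(3-methylbut-2-en-1-yl)-6-{2-[4-(triisopropylsilyloxy)phenyl]ethyl}benzoate | COC(=O)c1c(O)c(CC=C(C)C)c(O)cc1CCc1ccc(O[Si](C(C)C)(C(C)C)C(C)C)cc1
F6 | step 8 | methyl 2-hydroxy-3-(3-methylbut-2-en-1-yl)-4-[(2-methylbut-3-yn-2-yl)oxy]-6-{2-[4-(triisopropylsilyloxy)phenyl]ethyl}benzoate | COC(=O)c1c(O)c(CC=C(C)C)c(OC(C)(C)C#C)cc1CCc1ccc(O[Si](C(C)C)(C(C)C)C(C)C)cc1
F7 | step 8 | methyl 7-hydroxy-2,2-dimethyl-8-(3-methylbut-2-en-1-yl)-5-{2-[4-(triisopropylsilyloxy)phenyl]ethyl}-2H-chromene-6-carboxylate | COC(=O)c1c(O)c(CC=C(C)C)c2c(c1CCc1ccc(O[Si](C(C)C)(C(C)C)C(C)C)cc1)C=CC(C)(C)O2
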